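**Retrosynthetic overview**
- The strategy rests on C4 of the p-menth-1-ene ring. This fully substituted carbon carries the aroyloxy oxygen and the isopropyl group, is stereogenic only through the remote C1=C2 alkene, and lies 1,4 to the methyl-bearing C1. That is the "para" pattern of an isoprene Diels–Alder adduct of a 2-acyloxyacrolein.
- Disconnections: (a) both aryl–prenyl bonds, by a late twofold Stille coupling on a 3,5-dibromoarene; (b) isopropyl ← isopropenyl ← acetyl ← formyl at C4; (c) ring bonds C3–C4 and C5–C6, by [4+2] of isoprene with an acrolein that already carries the aroyl ester, so the hindered tertiary alcohol is never acylated.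
- Rings: the arene is bought; a temporary 1,3-dioxin ring is made and cleaved to unmask the dienophile; the cyclohexene is the only ring built (step 4).

Key step: step 4

Remark: the (R)-adduct requires the diene to add to the Re face of the dienophile α-carbon (OCOAr → CHO → CH2 clockwise). The Phe-Leu-derived triamine salt (both residues of the same configuration) is taken as whichever enantiomer exposes this face. The sense of induction should be confirmed on adduct 7 (X-ray, anomalous dispersion of bromine).

**Route**

Step 1
Reactants: 1 3,5-dibromo-4-methoxybenzoic acid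
Product: 2 3,5-dibromo-4-methoxybenzoyl chloride
Conditions: (COCl)2, DMF (cat.), CH2Cl2, 0 °C to rt; concentrated and used crude
Reagents that add atoms: oxalyl chloride, ClC(=O)C(=O)Cl
Why: Acyl chloride formation through the DMF-derived chloroiminium (Vilsmeier-type activation) should be clean, with only gaseous by-products, and the aryl bromides and methyl ether are inert.

Step 2
Reactants: 2 3,5-dibromo-4-methoxybenzoyl chloride; 3 2,2-dimethyl-1,3-dioxan-5-one
Product: 4 2,2-dimethyl-4H-1,3-dioxin-5-yl 3,5-dibromo-4-methoxybenzoate
Conditions: Et3N, DMAP (cat.), CH2Cl2, 0 °C to rt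
Reagents that add atoms: none
Why: The α-alkoxy ketone enolises readily with Et3N and the enol oxygen is acylated by the DMAP-derived acylpyridinium (enol ester formation by O-acylation), giving the dioxin that masks the acrolein.

Step 3
Reactants: 4 2,2-dimethyl-4H-1,3-dioxin-5-yl 3,5-dibromo-4-methoxybenzoate
Product: 5 3-oxoprop-1-en-2-yl 3,5-dibromo-4-methoxybenzoate (the α-aroyloxyacrolein)
Conditions: PhMe, 110–130 °C, acetone distilled off; used promptly
Reagents that add atoms: none
Why: Thermal retro-hetero-Diels–Alder cycloreversion of the 4H-1,3-dioxin should expel acetone and release the 2-acyloxyacrolein without acid or base.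

Step 4
Reactants: 5 3-oxoprop-1-en-2-yl 3,5-dibromo-4-methoxybenzoate; 6 isoprene
Product: 7 (1R)-1-formyl-4-methylcyclohex-3-en-1-yl 3,5-dibromo-4-methoxybenzoate
Conditions: chiral triamine H2NCH(CH2Ph)CH2NHCH(CH2CHMe2)CH2N(CH2)4 (10 mol%; the enantiomer that gives 7, as in the remark), C6F5SO3H (27.5 mol%), isoprene (excess), EtNO2, rt
Reagents that add atoms: none
Why: The primary amine of the catalyst salt condenses with the aldehyde of 5 to an aldiminium ion, isoprene adds in a concerted asynchronous [4+2], and hydrolysis releases 7 and the catalyst. The closest known reaction type is the enantioselective Diels–Alder reaction of α-acyloxyacroleins (para-alkoxybenzoyloxy examples included) with acyclic dienes under chiral primary ammonium sulfonate catalysis. The cyclohexene ring is closed by intermolecular [4+2] cycloaddition that forms C3–C4 and C5–C6 (p-menthene numbering) in one event and leaves the C1=C2 alkene. The only new stereocentre, C4, is controlled by the catalyst: an ammonium N–H hydrogen bond to the aroyloxy carbonyl locks the iminium conformation and the benzyl side chain shields one face, so with the appropriate catalyst enantiomer the diene should add to the Re face of the α-carbon and give R. The step needs para regioselectivity, which follows from the larger HOMO coefficient at the CH2 terminus next to the methyl-bearing carbon of isoprene pairing with the β-CH2 of the iminium ion, and facial selectivity, which the hydrogen-bonded catalyst secures; there is no endo/exo issue because the diene has no terminal substituent. The aryl bromides stand in for the prenyl groups, so no acid-sensitive alkene is exposed to the ammonium salt.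

Step 5
Reactants: 7 (1R)-1-formyl-4-methylcyclohex-3-en-1-yl 3,5-dibromo-4-methoxybenzoate
Product: 8 (1R)-1-(1-hydroxyethyl)-4-methylcyclohex-3-en-1-yl 3,5-dibromo-4-methoxybenzoate (both carbinol epimers)
Conditions: MeTi(OiPr)3, THF, −78 to −30 °C; quenched cold with 1 M HCl
Reagents that add atoms: methyltitanium triisopropoxide, C[Ti](OC(C)C)(OC(C)C)OC(C)C
Why: Organotitanium 1,2-addition: the weakly basic reagent adds to aldehydes but not to esters or aryl bromides, and the covalent titanium alkoxide, kept cold and quenched with acid, should not trigger 1,2-acyl migration from the tertiary to the secondary oxygen; the new carbinol centre is uncontrolled and is erased in the next step.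

Step 6
Reactants: 8 (1R)-1-(1-hydroxyethyl)-4-methylcyclohex-3-en-1-yl 3,5-dibromo-4-methoxybenzoate
Product: 9 (1R)-1-acetyl-4-methylcyclohex-3-en-1-yl 3,5-dibromo-4-methoxybenzoate
Conditions: Dess–Martin periodinane, CH2Cl2, 0 °C to rt
Reagents that add atoms: none
Why: Dess–Martin oxidation under near-neutral conditions should convert the secondary alcohol into the methyl ketone without touching the alkene, the ester or the quaternary stereocentre.

Step 7
Reactants: 9 (1R)-1-acetyl-4-methylcyclohex-3-en-1-yl 3,5-dibromo-4-methoxybenzoate
Product: 10 (1R)-4-methyl-1-(prop-1-en-2-yl)cyclohex-3-en-1-yl 3,5-dibromo-4-methoxybenzoate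
Conditions: Zn, CH2Br2, TiCl4 (reagent pre-formed in THF at 5 °C), then 9, CH2Cl2, 0 °C to rt
Reagents that add atoms: dibromomethane, BrCBr
Why: Takai–Lombardo methylenation: the non-basic zinc/titanium methylene reagent converts hindered, enolisable ketones into 1,1-disubstituted alkenes and leaves esters, aryl bromides and the α-oxygenated quaternary centre alone, where a phosphorus ylide could attack the ester.

Step 8
Reactants: 10 (1R)-4-methyl-1-(prop-1-en-2-yl)cyclohex-3-en-1-yl 3,5-dibromo-4-methoxybenzoate
Product: 11 (1R)-4-methyl-1-(propan-2-yl)cyclohex-3-en-1-yl 3,5-dibromo-4-methoxybenzoate ((R)-terpinen-4-yl ester)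
Conditions: H2 (1 atm), RhCl(PPh3)3 (5–10 mol%), PhH/EtOH, rt; stopped after uptake of 1 equiv H2
Reagents that add atoms: none
Why: Homogeneous hydrogenation with RhCl(PPh3)3 discriminates by alkene substitution, so the 1,1-disubstituted isopropenyl group should be saturated before the trisubstituted ring alkene, and this monovalent rhodium catalyst does not hydrogenolyse aryl bromides under these conditions.

Step 9
Reactants: 11 (1R)-4-methyl-1-(propan-2-yl)cyclohex-3-en-1-yl 3,5-dibromo-4-methoxybenzoate; 12 tributyl(3-methylbut-2-en-1-yl)stannane
Product: 14 (1R)-4-methyl-1-(propan-2-yl)cyclohex-3-en-1-yl 4-methoxy-3,5-bis(3-methylbut-2-en-1-yl)benzoate (target), via monoprenylated bromoarene 13 (not isolated)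
Conditions: 12 (3 equiv), Pd(PPh3)4 (10 mol%), DMF, 100 °C, degassed
Reagents that add atoms: none
Why: Twofold Stille coupling: oxidative addition of zerovalent palladium into each C–Br bond, prenyl transfer from tin, and reductive elimination from the less hindered primary terminus of the equilibrating allyl–palladium species should give the linear 3-methylbut-2-enyl group at both positions, with the tertiary homoallylic ester and the ring alkene inert under these neutral conditions.

**Compound list**
1 | 3,5-dibromo-4-methoxybenzoic acid | COc1c(Br)cc(C(=O)O)cc1Br | starting material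
2 | 3,5-dibromo-4-methoxybenzoyl chloride | COc1c(Br)cc(C(=O)Cl)cc1Br | intermediate
3 | 2,2-dimethyl-1,3-dioxan-5-one | CC1(C)OCC(=O)CO1 | starting material
4 | 2,2-dimethyl-4H-1,3-dioxin-5-yl 3,5-dibromo-4-methoxybenzoate | COc1c(Br)cc(C(=O)OC2=COC(C)(C)OC2)cc1Br | intermediate
5 | 3-oxoprop-1-en-2-yl 3,5-dibromo-4-methoxybenzoate | COc1c(Br)cc(C(=O)OC(=C)C=O)cc1Br | intermediate
6 | isoprene | C=CC(C)=C | starting material
7 | (1R)-1-formyl-4-methylcyclohex-3-en-1-yl 3,5-dibromo-4-methoxybenzoate | COc1c(Br)cc(C(=O)O[C@@]2(C=O)CC=C(C)CC2)cc1Br | intermediate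
8 | (1R)-1-(1-hydroxyethyl)-4-methylcyclohex-3-en-1-yl 3,5-dibromo-4-methoxybenzoate, carbinol epimers | COc1c(Br)cc(C(=O)O[C@@]2(C(C)O)CC=C(C)CC2)cc1Br | intermediate
9 | (1R)-1-acetyl-4-methylcyclohex-3-en-1-yl 3,5-dibromo-4-methoxybenzoate | COc1c(Br)cc(C(=O)O[C@@]2(C(C)=O)CC=C(C)CC2)cc1Br | intermediate
10 | (1R)-4-methyl-1-(prop-1-en-2-yl)cyclohex-3-en-1-yl 3,5-dibromo-4-methoxybenzoate | COc1c(Br)cc(C(=O)O[C@@]2(C(C)=C)CC=C(C)CC2)cc1Br | intermediate
11 | (1R)-4-methyl-1-(propan-2-yl)cyclohex-3-en-1-yl 3,5-dibromo-4-methoxybenzoate | COc1c(Br)cc(C(=O)O[C@@]2(C(C)C)CC=C(C)CC2)cc1Br | intermediate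
12 | tributyl(3-methylbut-2-en-1-yl)stannane | CC(C)=CC[Sn](CCCC)(CCCC)CCCC | starting material
13 | (1R)-4-methyl-1-(propan-2-yl)cyclohex-3-en-1-yl 3-bromo-4-methoxy-5-(3-methylbut-2-en-1-yl)benzoate | COc1c(Br)cc(C(=O)O[C@@]2(C(C)C)CC=C(C)CC2)cc1CC=C(C)C | intermediate
14 | (1R)-4-methyl-1-(propan-2-yl)cyclohex-3-en-1-yl 4-methoxy-3,5-bis(3-methylbut-2-en-1-yl)benzoate | COc1c(CC=C(C)C)cc(C(=O)O[C@@]2(C(C)C)CC=C(C)CC2)cc1CC=C(C)C | target

**Step count and risks**
Total step count: 9. Longest linear sequence: 9 steps (1 to 14).

Steps most likely to fail: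

1. Step 8, loss of chemoselectivity. The isopropenyl group sits on a fully substituted carbon, so its hydrogenation may be little faster than that of the ring alkene, leading to over-reduction or stalling. Fallback from 10, returning at 11: the ring alkene is masked first. mCPBA (CH2Cl2, 0 °C) should epoxidise the more electron-rich trisubstituted ring alkene in preference to the hindered, inductively deactivated isopropenyl group and give the ring epoxide of 10 F1 as a mixture of epoxide diastereomers. With one alkene left, hydrogenation (H2, 3–4 atm, RhCl(PPh3)3, PhH/EtOH) can be driven to completion to the isopropyl epoxide F2. Reductive deoxygenation through the iodohydrin (NaI, NaOAc, AcOH, then Zn) should restore the alkene in its original position and deliver 11.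

2. Step 5, acyl migration. In the metal alkoxide the aroyl group may shift from the tertiary to the new secondary oxygen, or the addition to the neopentyl-type aldehyde may be sluggish. Fallback from 7, returning at 9 and bypassing 8: the aldehyde is oxidised instead of alkylated. Pinnick oxidation (NaClO2, NaH2PO4, 2-methylbut-2-ene, t-BuOH/H2O) should give (1R)-1-[(3,5-dibromo-4-methoxybenzoyl)oxy]-4-methylcyclohex-3-ene-1-carboxylic acid F3. (COCl)2 with catalytic DMF in CH2Cl2 converts it into the acid chloride F4, and Me2CuLi (Et2O, −78 °C) should stop at methyl ketone 9. No alkoxide is ever generated next to the tertiary ester.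

3. Step 4, insufficient facial or regiochemical control. The dibromoaroyl carbonyl is a weaker hydrogen-bond acceptor than the para-alkoxybenzoyl precedent, which may lower enantioselectivity, and a racemic background reaction or polymerisation of 5 may compete. Fallback from 5 and 6, returning at 7: the cycloaddition is run without chiral control (PhMe, sealed tube, 80–100 °C, or catalytic ZnCl2 in CH2Cl2) to give the racemic adduct F5. The enantiomers are then separated by preparative chromatography on a chiral stationary phase, with crystallisation of the dibromoaroyl ester as a further means of enrichment; the (R)-enantiomer is 7.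

**Further compounds**
F1 | step 8 | 6-methyl-3-(prop-1-en-2-yl)-7-oxabicyclo[4.1.0]heptan-3-yl 3,5-dibromo-4-methoxybenzoate (ester-bearing carbon as in 10, epoxide diastereomers) | COc1c(Br)cc(C(=O)O[C@@]2(C(C)=C)CC3OC3(C)CC2)cc1Br
F2 | step 8 | 6-methyl-3-(propan-2-yl)-7-oxabicyclo[4.1.0]heptan-3-yl 3,5-dibromo-4-methoxybenzoate (ester-bearing carbon as in 11, epoxide diastereomers) | COc1c(Br)cc(C(=O)O[C@@]2(C(C)C)CC3OC3(C)CC2)cc1Br
F3 | step 5 | (1R)-1-[(3,5-dibromo-4-methoxybenzoyl)oxy]-4-methylcyclohex-3-ene-1-carboxylic acid | COc1c(Br)cc(C(=O)O[C@@]2(C(=O)O)CC=C(C)CC2)cc1Br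
F4 | step 5 | (1R)-1-(chlorocarbonyl)-4-methylcyclohex-3-en-1-yl 3,5-dibromo-4-methoxybenzoate | COc1c(Br)cc(C(=O)O[C@@]2(C(=O)Cl)CC=C(C)CC2)cc1Br
F5 | step 4 | racemic 1-formyl-4-methylcyclohex-3-en-1-yl 3,5-dibromo-4-methoxybenzoate | COc1c(Br)cc(C(=O)OC2(C=O)CC=C(C)CC2)cc1Br
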